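**Retrosynthetic overview**
- The depside ester bond between O4 of ring A and the C1' carboxyl carbon of ring B is cut last. Ring A is purchased methyl atrarate, and ring B is carried as its tribenzyl ether acid.
- The strategy rests on ring B (C1' acyl carbon, C2'–C4' OH, C5' H, C6' CH3): the oxygens on C2' and C4' are 1,3-related with C3' between them. The triol ester is therefore the enol tautomer of a 6-methyl-2,3,4-trioxocyclohexane-1-carboxylate, which is the C3'-methylene oxidation product of the 2,4-dioxo ring.
- That 2,4-dioxo ring is opened at C1'–C6' (Michael) and C3'–C4' (Claisen) to tert-butyl acetoacetate and methyl crotonate.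
- Ring order: ring B is the only ring built (step 1, dione level). It is oxidized at C3' and aromatized (steps 2–3), then benzylated, unmasked, joined to ring A and debenzylated (steps 4–7).

Key step: step 1

Remark on the chemistry: compounds 3–6 are racemic and undefined at C1' and C6' (both epimerizable). Both centres vanish on aromatization and the target has no stereocentre. Compound 4 is drawn as the diketo form although it should exist largely as an enol.

**Step 1**
Reactants: 1 tert-butyl 3-oxobutanoate (tert-butyl acetoacetate); 2 methyl (E)-but-2-enoate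
Product: 4 tert-butyl 6-methyl-2,4-dioxocyclohexane-1-carboxylate, via Michael adduct 3 (not isolated)
Conditions: KOtBu (1.1 equiv), tBuOH, rt then 80 °C; cold 1 M HCl to pH 3
Reagents that add atoms: none
Why: This is the base-mediated Michael–Claisen (Dieckmann-type) annulation, the classical acetoacetate–crotonate route to dihydroorsellinates: the potassium enolate of 1 adds through its doubly stabilized central carbon to the β-carbon of 2 (C1'–C6'), and after proton transfer the enolate of the acetyl methyl group acylates the methyl ester (C3'–C4') with loss of methoxide. Ring B closes in a 6-exo-trig mode, and deprotonation of the new 1,3-dione at C3' by the liberated alkoxide should pull the equilibria to the stable dione enolate. The two stereocentres formed (C1', C6') are not controlled and need not be, since both are epimerizable and are erased in step 3. The selectivity required is chemoselectivity between two enolate carbons and two ester carbonyls: the more acidic central carbon does the conjugate addition, only the methyl-ketone enolate reaches the methyl ester through a six-membered transition state, and the hindered tert-butyl ester is no acyl acceptor. Using tert-butoxide in tert-butanol avoids ester exchange at the tert-butyl ester.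

**Step 2**
Reactants: 4 tert-butyl 6-methyl-2,4-dioxocyclohexane-1-carboxylate
Product: 5 tert-butyl 3-diazo-6-methyl-2,4-dioxocyclohexane-1-carboxylate
Conditions: p-ABSA (1.05 equiv), Et3N (1.2 equiv), MeCN, 0 °C to rt
Reagents that add atoms: p-acetamidobenzenesulfonyl azide (p-ABSA), CC(=O)Nc1ccc(cc1)S(=O)(=O)N=[N+]=[N-]
Why: In this Regitz diazo transfer C3' is the only methylene between two ketones, the most acidic site and the only activated carbon with two hydrogens, so the diazo group should be delivered there and the tertiary C1'–H left alone.

**Step 3**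
Reactants: 5 tert-butyl 3-diazo-6-methyl-2,4-dioxocyclohexane-1-carboxylate
Product: 7 tert-butyl 2,3,4-trihydroxy-6-methylbenzoate, via cyclohexanetrione 6 (not isolated)
Conditions: DMDO (1.0 equiv, acetone), −20 to 0 °C; evaporate; NaOAc (cat.), AcOH/THF (degassed), rt, Ar
Reagents that add atoms: dimethyldioxirane (DMDO), CC1(C)OO1
Why: Oxygen-atom transfer from dimethyldioxirane to a 2-diazo-1,3-dione with loss of N2 is an established route to vicinal tricarbonyls, and the 2,3,4-trione formed is the keto tautomer of the pyrogallol ester, so buffered enolization (C1'–H, C5'–H, then C6'–H) should aromatize ring B as cyclohexane-1,2,3-triones are known to do.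

**Step 4**
Reactants: 7 tert-butyl 2,3,4-trihydroxy-6-methylbenzoate; 8 benzyl bromide
Product: 9 tert-butyl 2,3,4-tris(benzyloxy)-6-methylbenzoate
Conditions: BnBr (3.6 equiv), K2CO3 (4 equiv), DMF (degassed), 60 °C, Ar
Reagents that add atoms: benzyl bromide (8), BrCc1ccccc1
Why: Williamson etherification of all three phenols in a dipolar aprotic solvent, with excess halide and warming to bring in the chelated 2'-OH and exclusion of air to protect the electron-rich phenolates; the tert-butyl ester is inert to carbonate.

**Step 5**
Reactants: 9 tert-butyl 2,3,4-tris(benzyloxy)-6-methylbenzoate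
Product: 10 2,3,4-tris(benzyloxy)-6-methylbenzoic acid
Conditions: TFA/CH2Cl2 (1:4), 0 °C to rt, short reaction time
Reagents that add atoms: none
Why: Acidolysis of the tert-butyl ester goes through the tert-butyl cation (AAL1) and is therefore not slowed by the two ortho substituents, while aryl benzyl ethers should tolerate brief exposure to cold trifluoroacetic acid.

**Step 6**
Reactants: 10 2,3,4-tris(benzyloxy)-6-methylbenzoic acid; 11 methyl 2,4-dihydroxy-3,6-dimethylbenzoate (methyl atrarate)
Product: 13 methyl 2-hydroxy-3,6-dimethyl-4-{[2,3,4-tris(benzyloxy)-6-methylbenzoyl]oxy}benzoate, via mixed trifluoroacetic anhydride 12 (not isolated)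
Conditions: (CF3CO)2O (2.5 equiv), toluene, 0 °C to rt
Reagents that add atoms: none
Why: Trifluoroacetic anhydride-mediated esterification through the mixed anhydride (acylium-like acyl donor) is the established way to esterify 2,6-disubstituted benzoic acids with phenols in depside synthesis, and the free 4-OH of 11 should react in preference to the 2-OH, which is hydrogen-bonded to the ester carbonyl and flanked on both sides.

**Step 7**
Reactants: 13 methyl 2-hydroxy-3,6-dimethyl-4-{[2,3,4-tris(benzyloxy)-6-methylbenzoyl]oxy}benzoate
Product: 14 methyl 2-hydroxy-3,6-dimethyl-4-[(2,3,4-trihydroxy-6-methylbenzoyl)oxy]benzoate (target)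
Conditions: H2 (1 atm), 10% Pd/C, EtOAc, rt; filtration and evaporation under Ar
Reagents that add atoms: none
Why: Catalytic hydrogenolysis should cleave the three benzyl ethers under neutral conditions that leave the aryl ester, the methyl ester and the aromatic rings intact.

**Compound list**
1 | tert-butyl 3-oxobutanoate (tert-butyl acetoacetate) | CC(=O)CC(=O)OC(C)(C)C | starting material
2 | methyl (E)-but-2-enoate (methyl crotonate) | C/C=C/C(=O)OC | starting material
3 | 1-tert-butyl 5-methyl 2-acetyl-3-methylpentanedioate (Michael adduct, racemic diastereomer mixture) | COC(=O)CC(C)C(C(C)=O)C(=O)OC(C)(C)C | intermediate (not isolated)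
4 | tert-butyl 6-methyl-2,4-dioxocyclohexane-1-carboxylate (racemic, epimerizable at both centres) | CC1CC(=O)CC(=O)C1C(=O)OC(C)(C)C | intermediate
5 | tert-butyl 3-diazo-6-methyl-2,4-dioxocyclohexane-1-carboxylate (racemic, epimerizable) | CC1CC(=O)C(=[N+]=[N-])C(=O)C1C(=O)OC(C)(C)C | intermediate
6 | tert-butyl 6-methyl-2,3,4-trioxocyclohexane-1-carboxylate (racemic, epimerizable) | CC1CC(=O)C(=O)C(=O)C1C(=O)OC(C)(C)C | intermediate (not isolated)
7 | tert-butyl 2,3,4-trihydroxy-6-methylbenzoate | Cc1cc(O)c(O)c(O)c1C(=O)OC(C)(C)C | intermediate
8 | benzyl bromide | BrCc1ccccc1 | starting material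
9 | tert-butyl 2,3,4-tris(benzyloxy)-6-methylbenzoate | Cc1cc(OCc2ccccc2)c(OCc2ccccc2)c(OCc2ccccc2)c1C(=O)OC(C)(C)C | intermediate
10 | 2,3,4-tris(benzyloxy)-6-methylbenzoic acid | Cc1cc(OCc2ccccc2)c(OCc2ccccc2)c(OCc2ccccc2)c1C(=O)O | intermediate
11 | methyl 2,4-dihydroxy-3,6-dimethylbenzoate (methyl atrarate) | COC(=O)c1c(C)cc(O)c(C)c1O | starting material
12 | 2,3,4-tris(benzyloxy)-6-methylbenzoic trifluoroacetic anhydride | Cc1cc(OCc2ccccc2)c(OCc2ccccc2)c(OCc2ccccc2)c1C(=O)OC(=O)C(F)(F)F | intermediate (not isolated)
13 | methyl 2-hydroxy-3,6-dimethyl-4-{[2,3,4-tris(benzyloxy)-6-methylbenzoyl]oxy}benzoate | COC(=O)c1c(C)cc(OC(=O)c2c(C)cc(OCc3ccccc3)c(OCc3ccccc3)c2OCc2ccccc2)c(C)c1O | intermediate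
14 | methyl 2-hydroxy-3,6-dimethyl-4-[(2,3,4-trihydroxy-6-methylbenzoyl)oxy]benzoate | COC(=O)c1c(C)cc(OC(=O)c2c(C)cc(O)c(O)c2O)c(C)c1O | target

**Step count**
Total steps: 7. Longest linear sequence: 7 steps (1 and 2 to 14); methyl atrarate 11 and benzyl bromide 8 enter unchanged.

**Steps most likely to fail**

Step 3. The oxidant may not stop at the diazo carbon: it could hydroxylate the enolized β-keto ester at C1' or attack the electron-rich arene as it forms, and the trione may be held as its hydrate and enolize slowly. The fallback sets out from dione 4 and returns at 7. Condensation of 4 with N,N-dimethylformamide dimethyl acetal (toluene, rt) should give the enaminone tert-butyl 3-[(dimethylamino)methylidene]-6-methyl-2,4-dioxocyclohexane-1-carboxylate F1 (push–pull double bond, geometry not fixed). Cleavage of its electron-rich C=C bond with one equivalent of ozone (CH2Cl2, −78 °C, then Me2S), the enaminone route to vicinal tricarbonyls, would give the same trione 6 without a diazo intermediate or a dioxirane. The buffered tautomerization of step 3 then leads to 7.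

Step 6. Acyl transfer to the di-ortho-substituted carbonyl may stall, or the acid-promoted acyl donor may react at the wrong site of ring A (the chelated 2-OH, or carbon C5 in a Friedel–Crafts sense); partial loss of the 2'-benzyl ether in the acidic medium is also possible. The fallback sets out from acid 10 and returns at 13, replacing acid-mediated activation by an isolated acyl halide and an anionic nucleophile. Oxalyl chloride with catalytic DMF in CH2Cl2 should convert 10 into 2,3,4-tris(benzyloxy)-6-methylbenzoyl chloride F2. This is added to the monosodium phenoxide of 11 (NaH, 1.0 equiv, THF, 0 °C), in which the more acidic, unchelated 4-OH is the one deprotonated, to give 13.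

Step 4. The triphenolate may be degraded oxidatively before it is fully alkylated, and the chelated, doubly flanked 2'-OH may be benzylated incompletely. The fallback sets out from triol 7 and returns at target 14, using acyl protection that needs no phenoxide. Acetylation of 7 (Ac2O, pyridine, cat. DMAP, CH2Cl2, 0 °C) should give tert-butyl 2,3,4-tris(acetyloxy)-6-methylbenzoate F3. Acidolysis (TFA/CH2Cl2) would give 2,3,4-tris(acetyloxy)-6-methylbenzoic acid F4. Under the conditions of step 6 this acid would pass through 2,3,4-tris(acetyloxy)-6-methylbenzoic trifluoroacetic anhydride F5 and acylate 11 to methyl 2-hydroxy-3,6-dimethyl-4-{[2,3,4-tris(acetyloxy)-6-methylbenzoyl]oxy}benzoate F6. Acid-catalysed methanolysis of the three unhindered aryl acetates (HCl in MeOH, 0 °C to rt, Ar) should spare the di-ortho-substituted depside ester and release 14.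

**Further compounds**
F1 | step 3 | tert-butyl 3-[(dimethylamino)methylidene]-6-methyl-2,4-dioxocyclohexane-1-carboxylate | CC1CC(=O)C(=CN(C)C)C(=O)C1C(=O)OC(C)(C)C
F2 | step 6 | 2,3,4-tris(benzyloxy)-6-methylbenzoyl chloride | Cc1cc(OCc2ccccc2)c(OCc2ccccc2)c(OCc2ccccc2)c1C(Cl)=O
F3 | step 4 | tert-butyl 2,3,4-tris(acetyloxy)-6-methylbenzoate | CC(=O)Oc1cc(C)c(C(=O)OC(C)(C)C)c(OC(C)=O)c1OC(C)=O
F4 | step 4 | 2,3,4-tris(acetyloxy)-6-methylbenzoic acid | CC(=O)Oc1cc(C)c(C(=O)O)c(OC(C)=O)c1OC(C)=O
F5 | step 4 | 2,3,4-tris(acetyloxy)-6-methylbenzoic trifluoroacetic anhydride | CC(=O)Oc1cc(C)c(C(=O)OC(=O)C(F)(F)F)c(OC(C)=O)c1OC(C)=O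
F6 | step 4 | methyl 2-hydroxy-3,6-dimethyl-4-{[2,3,4-tris(acetyloxy)-6-methylbenzoyl]oxy}benzoate | COC(=O)c1c(C)cc(OC(=O)c2c(C)cc(OC(C)=O)c(OC(C)=O)c2OC(C)=O)c(C)c1O
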